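The earlier runs and the new flask are simulated with constants of no real substance; scatter was added.

The easy mistake is to hold the new flasks against the earlier runs hour by hour, though north-east and west were charged more heavily than blue and violet.

| setting | north-east | west | blue | violet |
|---|---|---|---|---|
| starting material | 0.35 M | 0.55 M | 0.25 M | 0.25 M |
| temperature | 75 °C | 94 °C | 98 °C | 90 °C |
| remark | run made earlier | run made earlier |  |  |
| time |  |  | 6.0 h | 6.0 h |

| run | time / h | open dimer / % | ring / % | open trimer / % | starting material / % |
|---|---|---|---|---|---|
| north-east | 0.667 | 27.7 | 13.0 | 30.3 | 31.0 |
| north-east | 2.00 | 19.5 | 18.4 | 51.8 | 9.9 |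
| north-east | 3.00 | 18.7 | 17.9 | 57.0 | 6.5 |
| north-east | 5.00 | 14.2 | 16.8 | 63.4 | 3.8 |
| north-east | 8.00 | 10.0 | 12.9 | 70.5 | 4.8 |
| west | 0.250 | 29.3 | 18.4 | 39.2 | 14.2 |
| west | 0.500 | 22.2 | 16.3 | 50.9 | 8.9 |
| west | 1.00 | 18.2 | 9.9 | 65.6 | 6.2 |
| west | 2.00 | 12.3 | 5.8 | 78.3 | 3.6 |
| west | 4.00 | 7.7 | 4.4 | 88.1 | 4.3 |

(standard deviation of a reading: 1 percentage point)

* which of these there is most of at the end, counted by the starting material in it, blue (starting material / open dimer / ring / open trimer)
* which of these there is most of at the end, counted by the starting material in it, violet (starting material / open dimer / ring / open trimer)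
* final amount of the leader among these, as a percentage of the starting material charged, in blue
* final amount of the leader among these, as a percentage of the starting material charged, in violet

- in percentages every species weighs as the starting material in it: one open dimer counts as two
- in percentages every species weighs as the starting material in it: one open trimer counts as three
- what was read earlier has a scatter of 1 percentage point, one standard deviation

In west, ring over starting material reads 1.60 at 1.00 h, 1.61 at 2.00 h and 1.02 at 4.00 h, where a scatter of 1 percentage point weighs heavily on both amounts, so ring is taken here as a resting state, held in balance with starting material. If that balance stands and the other steps pair molecule with molecule, fractions of the charge at one temperature follow the charge-time, the charge multiplied by the time. Blue and violet both have: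

90.0 M·min

West reaches this charge-time at 2.73 h, north-east at 4.29 h. Reading between the points gives open trimer at:

west: 81.9 %; north-east: 61.1 %

So violet is placed between these two, and blue, hotter than west, above 81.9 %; both bounds are estimates from scattered readings. On the lower bound the other species in violet share 38.9 %, so open trimer is the expected leader there, and in blue, with its bound at 81.9 %, as well.

To tighten this, north-east ends at 70.5 %, which west matches at 1.39 h. West's readings therefore put its clock ahead by:

3.67 over the gap between those runs, and, spread evenly by the degree, 1.32 over the step from west to blue or from violet to west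

This factor stays below the 1.47 that would carry blue past west's last reading, so that reading, 88.1 %, is taken as blue's ceiling. Dividing or multiplying 2.73 h by the factor gives:

violet: 78.7 %; blue: 86.1 %

The forecast names open trimer for both, at 85 % in blue and 77 % in violet, both inside these brackets, and ends with “Dilution favours ring slightly, so I shade these down”.

The flasks give open trimer at 86.9 % in blue and open trimer at 78.7 % in violet.

    starting material ⇌ ring (K = 1.50, k = 6.20 × 10⁻⁴ s⁻¹, Ea = 122 kJ mol⁻¹, ΔH = −33.0 kJ mol⁻¹)
    2 starting material → open dimer (k = 0.00256 L mol⁻¹ s⁻¹, Ea = 79.0 kJ mol⁻¹)
    starting material + open dimer → open trimer (k = 0.00509 L mol⁻¹ s⁻¹, Ea = 60.0 kJ mol⁻¹)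
    (constants at 90 °C)

Blue and violet share the charge-time 90.0 M·min, so the gap between them belongs to the difference in temperature: at violet's temperature, blue's open trimer stands at 78.7 % instead of 86.9 %. Violet read at 25 h has a charge-time of 375 M·min, beyond west's last reading, and there open trimer stands at 94.2 %, with ring at 1.46 %.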